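Ring A is built de novo on the diaryl ether oxygen instead of arylating a crowded phenol. Ring A carries oxygen at C2, carbon at C1 and oxygen at C6, with C3 alkyl and C4/C5 unsubstituted, which is the pattern a vinylketene–ynol ether benzannulation produces. In one operation the key step forms C1–C2, C5–C6 and C2–C3, closes ring A as its C2 phenol, and sets four contiguous substituents with the hindered ether already in place. Its precursors are a chiral-pool (E)-diazo enone carrying the (R)-methoxy stereocentre and a ring B aryloxyalkyne (MOM ether, dioxolane, silyloxymethyl terminus).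

Key step: step 10

Remark: ring A is numbered from the carboxyl carbon (C1) to the aryloxy carbon (C6) and ring B is the formyl-bearing ring; iodomethane, the phosphorane, MsN3 and the silyl reagents are assumed to be purchased.

Step 1
Reactants: 1 (R)-2-hydroxy-4-methylpentanoic acid
Product: 2 methyl (R)-2-methoxy-4-methylpentanoate
Conditions: MeI (excess), Ag2O, MeCN, rt, dark
Reagents that add atoms: iodomethane, CI
Why: Purdie methylation alkylates carboxylate and hydroxyl without a strong base, so the α-stereocentre taken from the chiral pool is not enolised and stays (R).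

Step 2
Reactants: 2 methyl (R)-2-methoxy-4-methylpentanoate
Product: 4 (3E,5R)-5-methoxy-7-methyloct-3-en-2-one, via (R)-2-methoxy-4-methylpentanal 3 (not isolated)
Conditions: iBu2AlH, CH2Cl2, −78 °C; MeOH; then Ph3P=CHC(O)CH3, −78 °C to 40 °C
Reagents that add atoms: 1-(triphenylphosphoranylidene)propan-2-one, CC(=O)C=P(c1ccccc1)(c1ccccc1)c1ccccc1
Why: low-temperature hydride reduction of the α-alkoxy ester stops at the aldehyde level and the stabilised ylide traps the aldehyde in the same flask (E-selective Wittig olefination), so the epimerisable α-methoxy aldehyde is never handled and C5 keeps its configuration.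

Step 3
Reactants: 4 (3E,5R)-5-methoxy-7-methyloct-3-en-2-one
Product: 6 (3E,5R)-1-diazo-5-methoxy-7-methyloct-3-en-2-one, via trifluoroacetyl diketone 5 (not isolated)
Conditions: LiN(SiMe3)2, THF, −78 °C; CF3CO2CH2CF3; then MsN3, Et3N, H2O, MeCN, rt
Reagents that add atoms: methanesulfonyl azide, CS(=O)(=O)N=[N+]=[N-]; 2,2,2-trifluoroethyl trifluoroacetate, O=C(OCC(F)(F)F)C(F)(F)F (its atoms stay in 5 only)
Why: detrifluoroacetylative diazo transfer (Regitz-type) after kinetic deprotonation of the methyl group is the standard entry to α′-diazo enones, avoids the pyrazoline formation seen when enoyl chlorides meet diazomethane, and does not touch the γ-stereocentre.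

Step 4
Reactants: 7 4-methylcatechol
Product: 8 2,3-dihydroxy-5-methylbenzaldehyde
Conditions: (CH2O)n, MgCl2, Et3N, MeCN, reflux; aq. HCl
Reagents that add atoms: formaldehyde (as paraformaldehyde), C=O
Why: magnesium-phenoxide-directed ortho-formylation (Casnati–Skattebøl reaction) places CHO only ortho to a hydroxyl, and of the two such positions the one not flanked by the methyl group is the accessible one.

Step 5
Reactants: 8 2,3-dihydroxy-5-methylbenzaldehyde
Product: 9 2-hydroxy-3-(methoxymethoxy)-5-methylbenzaldehyde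
Conditions: NaH (2.2 equiv), THF–DMSO, 0 °C to rt; MOMCl (1.0 equiv)
Reagents that add atoms: chloromethyl methyl ether, COCCl
Why: after double deprotonation the 3-oxide, which is neither conjugated with nor chelated to the formyl group, is the more nucleophilic oxygen, so one equivalent of electrophile gives the 3-O-MOM ether (Williamson-type O-alkylation) and leaves the 2-hydroxyl for the alkyne; an acetal was chosen over a silyl group because it cannot migrate between the catechol oxygens.

Step 6
Reactants: 9 2-hydroxy-3-(methoxymethoxy)-5-methylbenzaldehyde; 10 trichloroethylene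
Product: 12 2-{[(E)-1,2-dichloroethenyl]oxy}-3-(methoxymethoxy)-5-methylbenzaldehyde, via dichloroacetylene 11 (not isolated)
Conditions: K2CO3, DMF, 70 °C
Reagents that add atoms: none
Why: base-induced dehydrochlorination of 10 gives dichloroacetylene at low stationary concentration, to which the phenoxide adds in anti fashion (nucleophilic vinylation), the established route to aryl (E)-1,2-dichlorovinyl ethers; aldehyde and MOM ether are inert to carbonate.

Step 7
Reactants: 12 2-{[(E)-1,2-dichloroethenyl]oxy}-3-(methoxymethoxy)-5-methylbenzaldehyde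
Product: 13 2-[2-{[(E)-1,2-dichloroethenyl]oxy}-3-(methoxymethoxy)-5-methylphenyl]-1,3-dioxolane
Conditions: Me3SiOCH2CH2OSiMe3, Me3SiOTf (cat.), CH2Cl2, −78 to −20 °C; pyridine
Reagents that add atoms: 1,2-bis(trimethylsilyloxy)ethane, C[Si](C)(C)OCCO[Si](C)(C)C
Why: silyl-transfer acetalisation under aprotic catalysis forms the dioxolane without water or protic acid, so the MOM aryl ether and the dichlorovinyl ether survive, and the acetal shields the formyl group from n-BuLi and from the later oxidation.

Step 8
Reactants: 13 2-[2-{[(E)-1,2-dichloroethenyl]oxy}-3-(methoxymethoxy)-5-methylphenyl]-1,3-dioxolane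
Product: 16 3-[2-(1,3-dioxolan-2-yl)-6-(methoxymethoxy)-4-methylphenoxy]prop-2-yn-1-ol, via chloroethynyl aryl ether 14 (not isolated), via lithium aryloxyacetylide 15 (not isolated)
Conditions: n-BuLi (2.3 equiv), THF, −78 °C; (CH2O)n, −78 °C to rt; aq. NH4Cl
Reagents that add atoms: formaldehyde (as paraformaldehyde), C=O; n-butyllithium, [Li]CCCC (lithium stays in 15 only)
Why: elimination of HCl followed by chlorine–lithium exchange converts the dichlorovinyl ether into the lithium acetylide, which adds to formaldehyde (acetylide 1,2-addition); acetal, MOM ether and arene offer no competing site at −78 °C.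

Step 9
Reactants: 16 3-[2-(1,3-dioxolan-2-yl)-6-(methoxymethoxy)-4-methylphenoxy]prop-2-yn-1-ol
Product: 17 tert-butyl({3-[2-(1,3-dioxolan-2-yl)-6-(methoxymethoxy)-4-methylphenoxy]prop-2-yn-1-yl}oxy)dimethylsilane
Conditions: TBSCl, imidazole, CH2Cl2, 0 °C to rt
Reagents that add atoms: tert-butyldimethylsilyl chloride, CC(C)(C)[Si](C)(C)Cl
Why: silylation of a primary alcohol under mildly basic conditions that the acid-sensitive ynol ether tolerates; a free hydroxyl would be acylated by the ketene in step 10.

Step 10
Reactants: 6 (3E,5R)-1-diazo-5-methoxy-7-methyloct-3-en-2-one (1.5 equiv, added in portions); 17 tert-butyl({3-[2-(1,3-dioxolan-2-yl)-6-(methoxymethoxy)-4-methylphenoxy]prop-2-yn-1-yl}oxy)dimethylsilane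
Product: 21 2-{[(tert-butyldimethylsilyl)oxy]methyl}-3-[2-(1,3-dioxolan-2-yl)-6-(methoxymethoxy)-4-methylphenoxy]-6-[(1R)-1-methoxy-3-methylbutyl]phenol, via vinylketene 18 (not isolated), via alkenylcyclobutenone 19 (not isolated), via dienylketene 20 (not isolated)
Conditions: hν (365 nm), ClCH2CH2Cl, rt; then 80 °C
Reagents that add atoms: none
Why: Light expels N2 from 6 and the alkenyl group migrates (photochemical Wolff rearrangement) to give vinylketene 18, which undergoes (2+2) cycloaddition with ynol ether 17, the alkyne carbon remote from oxygen attacking the ketene carbonyl carbon, to give cyclobutenone 19 with the C1–C2 and C5–C6 bonds in place. Heating opens 19 by four-electron electrocyclic cleavage of the bond between the carbonyl carbon and C5 to give dienylketene 20, six-electron electrocyclisation then forms C2–C3 and closes the six-membered ring A, and tautomerisation gives phenol 21. The closest known reaction type is the Danheiser benzannulation of photochemically generated vinylketenes with alkoxy- and siloxyalkynes; an aryl ynol ether belongs to the same ketenophile class, and the two ortho substituents of ring B twist the aryl group so that the oxygen lone pair conjugates with the alkyne and not with the arene. No stereocentre is created (C4 of 19 is transient and erased on ring opening), and the (R)-centre from 1 is a spectator under these neutral conditions. The step needs regioselectivity, which the polarisation of the ynol ether secures by placing the aryloxy carbon at C6, meta to the new hydroxyl, with the CH2OTBS carbon between them, and chemoselectivity, which rests on 365 nm light absorbed only by the diazo ketone and on the absence of a β-hydrogen in an aryl ynol ether, which excludes retro-ene loss of ketene at 80 °C.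

Step 11
Reactants: 21 2-{[(tert-butyldimethylsilyl)oxy]methyl}-3-[2-(1,3-dioxolan-2-yl)-6-(methoxymethoxy)-4-methylphenoxy]-6-[(1R)-1-methoxy-3-methylbutyl]phenol
Product: 22 tert-butyl({6-[2-(1,3-dioxolan-2-yl)-6-(methoxymethoxy)-4-methylphenoxy]-2-methoxy-3-[(1R)-1-methoxy-3-methylbutyl]phenyl}methoxy)dimethylsilane
Conditions: MeI, K2CO3, DMF, rt
Reagents that add atoms: iodomethane, CI
Why: Williamson methylation of the crude, hindered C2 phenol at room temperature caps it before the phenoxide can assist loss of the neighbouring benzylic methoxy group (ortho-quinone methide pathway), so the stereocentre is kept.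

Step 12
Reactants: 22 tert-butyl({6-[2-(1,3-dioxolan-2-yl)-6-(methoxymethoxy)-4-methylphenoxy]-2-methoxy-3-[(1R)-1-methoxy-3-methylbutyl]phenyl}methoxy)dimethylsilane
Product: 23 {6-[2-(1,3-dioxolan-2-yl)-6-(methoxymethoxy)-4-methylphenoxy]-2-methoxy-3-[(1R)-1-methoxy-3-methylbutyl]phenyl}methanol
Conditions: Bu4NF, THF, 0 °C to rt; aq. NH4Cl
Reagents that add atoms: none
Why: fluoride-induced desilylation of a primary silyl ether, to which acetals and ethers are inert.

Step 13
Reactants: 23 {6-[2-(1,3-dioxolan-2-yl)-6-(methoxymethoxy)-4-methylphenoxy]-2-methoxy-3-[(1R)-1-methoxy-3-methylbutyl]phenyl}methanol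
Product: 25 6-[2-(1,3-dioxolan-2-yl)-6-(methoxymethoxy)-4-methylphenoxy]-2-methoxy-3-[(1R)-1-methoxy-3-methylbutyl]benzoic acid, via ring A aldehyde 24 (not isolated)
Conditions: TEMPO (cat.), NaOCl (cat.), NaClO2, MeCN–phosphate buffer (pH 6.7), 35 °C; acidify to pH 4
Reagents that add atoms: sodium chlorite, [Na+].[O-]Cl=O
Why: oxoammonium-mediated oxidation gives the aldehyde and chlorite carries it on to the acid in the same pot (TEMPO-catalysed oxidation combined with Pinnick-type chlorite oxidation); the near-neutral buffer preserves dioxolane and MOM ether, and the low hypochlorite level disfavours ring chlorination.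

Step 14
Reactants: 25 6-[2-(1,3-dioxolan-2-yl)-6-(methoxymethoxy)-4-methylphenoxy]-2-methoxy-3-[(1R)-1-methoxy-3-methylbutyl]benzoic acid
Product: 27 6-(2-formyl-6-hydroxy-4-methylphenoxy)-2-methoxy-3-[(1R)-1-methoxy-3-methylbutyl]benzoic acid, via MOM-protected formyl acid 26 (not isolated)
Conditions: 2 M aq. HCl, THF, rt to 40 °C
Reagents that add atoms: water, O
Why: acid-catalysed acetal hydrolysis removes first the dioxolane and then the MOM ether; the benzylic methyl ether is expected to resist ionisation because the meta carboxyl group and the twisted C2 methoxy group destabilise the benzylic cation, so the (R)-centre survives.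

Compound list
1 | (R)-2-hydroxy-4-methylpentanoic acid | CC(C)C[C@@H](O)C(=O)O | starting material
2 | methyl (R)-2-methoxy-4-methylpentanoate | COC(=O)[C@@H](CC(C)C)OC | intermediate
3 | (R)-2-methoxy-4-methylpentanal | O=C[C@@H](CC(C)C)OC | intermediate (not isolated)
4 | (3E,5R)-5-methoxy-7-methyloct-3-en-2-one | CC(=O)/C=C/[C@@H](CC(C)C)OC | intermediate
5 | (5E,7R)-1,1,1-trifluoro-7-methoxy-9-methyldec-5-ene-2,4-dione | O=C(CC(=O)C(F)(F)F)/C=C/[C@@H](CC(C)C)OC | intermediate (not isolated)
6 | (3E,5R)-1-diazo-5-methoxy-7-methyloct-3-en-2-one | [N-]=[N+]=CC(=O)/C=C/[C@@H](CC(C)C)OC | intermediate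
7 | 4-methylcatechol | Cc1ccc(O)c(O)c1 | starting material
8 | 2,3-dihydroxy-5-methylbenzaldehyde | Cc1cc(O)c(O)c(C=O)c1 | intermediate
9 | 2-hydroxy-3-(methoxymethoxy)-5-methylbenzaldehyde | COCOc1cc(C)cc(C=O)c1O | intermediate
10 | trichloroethylene | ClC=C(Cl)Cl | starting material
11 | dichloroacetylene | ClC#CCl | intermediate (not isolated)
12 | 2-{[(E)-1,2-dichloroethenyl]oxy}-3-(methoxymethoxy)-5-methylbenzaldehyde | Cl/C=C(/Cl)Oc1c(OCOC)cc(C)cc1C=O | intermediate
13 | 2-[2-{[(E)-1,2-dichloroethenyl]oxy}-3-(methoxymethoxy)-5-methylphenyl]-1,3-dioxolane | Cl/C=C(/Cl)Oc1c(OCOC)cc(C)cc1C1OCCO1 | intermediate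
14 | 2-[2-(chloroethynyloxy)-3-(methoxymethoxy)-5-methylphenyl]-1,3-dioxolane | ClC#COc1c(OCOC)cc(C)cc1C1OCCO1 | intermediate (not isolated)
15 | lithium [2-(1,3-dioxolan-2-yl)-6-(methoxymethoxy)-4-methylphenoxy]acetylide | [Li]C#COc1c(OCOC)cc(C)cc1C1OCCO1 | intermediate (not isolated)
16 | 3-[2-(1,3-dioxolan-2-yl)-6-(methoxymethoxy)-4-methylphenoxy]prop-2-yn-1-ol | OCC#COc1c(OCOC)cc(C)cc1C1OCCO1 | intermediate
17 | tert-butyl({3-[2-(1,3-dioxolan-2-yl)-6-(methoxymethoxy)-4-methylphenoxy]prop-2-yn-1-yl}oxy)dimethylsilane | CC(C)(C)[Si](C)(C)OCC#COc1c(OCOC)cc(C)cc1C1OCCO1 | intermediate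
18 | (3E,5R)-5-methoxy-7-methylocta-1,3-dien-1-one | O=C=C/C=C/[C@@H](CC(C)C)OC | intermediate (not isolated)
19 | 2-{[(tert-butyldimethylsilyl)oxy]methyl}-3-[2-(1,3-dioxolan-2-yl)-6-(methoxymethoxy)-4-methylphenoxy]-4-[(1E,3R)-3-methoxy-5-methylhex-1-en-1-yl]cyclobut-2-en-1-one (both C4 epimers) | O=C1C(CO[Si](C)(C)C(C)(C)C)=C(Oc2c(OCOC)cc(C)cc2C2OCCO2)C1/C=C/[C@@H](CC(C)C)OC | intermediate (not isolated)
20 | (3E,5E,7R)-2-{[(tert-butyldimethylsilyl)oxy]methyl}-3-[2-(1,3-dioxolan-2-yl)-6-(methoxymethoxy)-4-methylphenoxy]-7-methoxy-9-methyldeca-1,3,5-trien-1-one | O=C=C(CO[Si](C)(C)C(C)(C)C)/C(Oc1c(OCOC)cc(C)cc1C1OCCO1)=C\C=C\[C@@H](CC(C)C)OC | intermediate (not isolated)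
21 | 2-{[(tert-butyldimethylsilyl)oxy]methyl}-3-[2-(1,3-dioxolan-2-yl)-6-(methoxymethoxy)-4-methylphenoxy]-6-[(1R)-1-methoxy-3-methylbutyl]phenol | Oc1c([C@@H](CC(C)C)OC)ccc(Oc2c(OCOC)cc(C)cc2C2OCCO2)c1CO[Si](C)(C)C(C)(C)C | intermediate
22 | tert-butyl({6-[2-(1,3-dioxolan-2-yl)-6-(methoxymethoxy)-4-methylphenoxy]-2-methoxy-3-[(1R)-1-methoxy-3-methylbutyl]phenyl}methoxy)dimethylsilane | COc1c([C@@H](CC(C)C)OC)ccc(Oc2c(OCOC)cc(C)cc2C2OCCO2)c1CO[Si](C)(C)C(C)(C)C | intermediate
23 | {6-[2-(1,3-dioxolan-2-yl)-6-(methoxymethoxy)-4-methylphenoxy]-2-methoxy-3-[(1R)-1-methoxy-3-methylbutyl]phenyl}methanol | COc1c([C@@H](CC(C)C)OC)ccc(Oc2c(OCOC)cc(C)cc2C2OCCO2)c1CO | intermediate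
24 | 6-[2-(1,3-dioxolan-2-yl)-6-(methoxymethoxy)-4-methylphenoxy]-2-methoxy-3-[(1R)-1-methoxy-3-methylbutyl]benzaldehyde | COc1c([C@@H](CC(C)C)OC)ccc(Oc2c(OCOC)cc(C)cc2C2OCCO2)c1C=O | intermediate (not isolated)
25 | 6-[2-(1,3-dioxolan-2-yl)-6-(methoxymethoxy)-4-methylphenoxy]-2-methoxy-3-[(1R)-1-methoxy-3-methylbutyl]benzoic acid | COc1c([C@@H](CC(C)C)OC)ccc(Oc2c(OCOC)cc(C)cc2C2OCCO2)c1C(=O)O | intermediate
26 | 6-[2-formyl-6-(methoxymethoxy)-4-methylphenoxy]-2-methoxy-3-[(1R)-1-methoxy-3-methylbutyl]benzoic acid | COc1c([C@@H](CC(C)C)OC)ccc(Oc2c(OCOC)cc(C)cc2C=O)c1C(=O)O | intermediate (not isolated)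
27 | 6-(2-formyl-6-hydroxy-4-methylphenoxy)-2-methoxy-3-[(1R)-1-methoxy-3-methylbutyl]benzoic acid | COc1c([C@@H](CC(C)C)OC)ccc(Oc2c(O)cc(C)cc2C=O)c1C(=O)O | target

Total step count: 14.
Longest linear sequence: 11 steps (7 to 27 through steps 4 to 14); the diazo ketone branch (steps 1 to 3) joins at step 10.

Steps most likely to fail

Step 10. An aryloxy group donates less to the alkyne than an alkoxy or siloxy group, so capture of the short-lived vinylketene may lose out to ketene self-condensation, and the ynol ether may be consumed by adventitious acid. The fallback builds ring A with a siloxyalkyne of established reactivity and makes the ether bond afterwards; it leaves the route at 6 (with 9 as the ring B source) and returns at 22.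
- Lithiation of commercial tert-butyldimethyl(prop-2-yn-1-yloxy)silane (n-BuLi), oxidation of the acetylide to the ynolate with LiOOtBu and O-silylation with iPr3SiOTf should give tert-butyldimethyl{[3-(triisopropylsilyloxy)prop-2-yn-1-yl]oxy}silane F1.
- Irradiation and heating of 6 with F1 as in step 10 should give 2-{[(tert-butyldimethylsilyl)oxy]methyl}-6-[(1R)-1-methoxy-3-methylbutyl]-3-[(triisopropylsilyl)oxy]phenol F2.
- Methylation (MeI, K2CO3, DMF) gives tert-butyl({2-methoxy-3-[(1R)-1-methoxy-3-methylbutyl]-6-[(triisopropylsilyl)oxy]phenyl}methoxy)dimethylsilane F3.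
- One equivalent of Bu4NF at −20 °C should cleave the aryl silyl ether well before the primary alkyl silyl ether, giving 2-{[(tert-butyldimethylsilyl)oxy]methyl}-3-methoxy-4-[(1R)-1-methoxy-3-methylbutyl]phenol F4.
- Phenol 9 is converted (Tf2O, pyridine) into 2-formyl-6-(methoxymethoxy)-4-methylphenyl trifluoromethanesulfonate F5.
- Buchwald–Hartwig etherification of F5 with F4 (Pd(OAc)2, tBuXPhos, K3PO4, toluene, 80 °C), an electronically matched pair of electron-poor triflate and electron-rich phenol, should give 2-(2-{[(tert-butyldimethylsilyl)oxy]methyl}-3-methoxy-4-[(1R)-1-methoxy-3-methylbutyl]phenoxy)-3-(methoxymethoxy)-5-methylbenzaldehyde F6.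
- Acetalisation of F6 as in step 7 returns to 22.
- F4 is a phenol para to the benzylic ether, which the main route avoids. It would be used at once, its phenoxide kept heterogeneous and at or below 80 °C, and the enantiomeric purity of F6 checked before going on.

Step 8. Paraformaldehyde depolymerises slowly at low temperature, so acetylide 15 may be quenched as the terminal ynol ether or decay before it is captured. The fallback replaces hydroxymethylation by acylation and reduction; it sets out from 13 and returns at 16. Acetylide 15 is generated as in step 8 and trapped at −78 °C with the soluble electrophile methyl chloroformate to give methyl 3-[2-(1,3-dioxolan-2-yl)-6-(methoxymethoxy)-4-methylphenoxy]prop-2-ynoate F7. Reduction of the ester with iBu2AlH (CH2Cl2, −78 to 0 °C) returns to 16.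

Step 4. Both catechol oxygens can chelate magnesium and slow the transfer of formaldehyde, and formylation may be shared with the position between hydroxyl and methyl. The fallback uses directed ortho-metalation instead of electrophilic formylation; it sets out from 7 and returns at 9, which also makes step 5 unnecessary.
- MOMCl and iPr2NEt give 1,2-bis(methoxymethoxy)-4-methylbenzene F8.
- n-BuLi/TMEDA in THF at 0 °C lithiates the unhindered position next to an OMOM group, and DMF then gives 2,3-bis(methoxymethoxy)-5-methylbenzaldehyde F9.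
- Brief treatment with dilute aqueous HCl in THF at rt removes selectively the MOM group ortho to the formyl group, whose phenol is the better leaving group and is hydrogen-bonded to the carbonyl, which returns to 9.

Further compounds
F1 | step 10 | tert-butyldimethyl{[3-(triisopropylsilyloxy)prop-2-yn-1-yl]oxy}silane | CC(C)[Si](OC#CCO[Si](C)(C)C(C)(C)C)(C(C)C)C(C)C
F2 | step 10 | 2-{[(tert-butyldimethylsilyl)oxy]methyl}-6-[(1R)-1-methoxy-3-methylbutyl]-3-[(triisopropylsilyl)oxy]phenol | Oc1c([C@@H](CC(C)C)OC)ccc(O[Si](C(C)C)(C(C)C)C(C)C)c1CO[Si](C)(C)C(C)(C)C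
F3 | step 10 | tert-butyl({2-methoxy-3-[(1R)-1-methoxy-3-methylbutyl]-6-[(triisopropylsilyl)oxy]phenyl}methoxy)dimethylsilane | COc1c([C@@H](CC(C)C)OC)ccc(O[Si](C(C)C)(C(C)C)C(C)C)c1CO[Si](C)(C)C(C)(C)C
F4 | step 10 | 2-{[(tert-butyldimethylsilyl)oxy]methyl}-3-methoxy-4-[(1R)-1-methoxy-3-methylbutyl]phenol | COc1c([C@@H](CC(C)C)OC)ccc(O)c1CO[Si](C)(C)C(C)(C)C
F5 | step 10 | 2-formyl-6-(methoxymethoxy)-4-methylphenyl trifluoromethanesulfonate | COCOc1cc(C)cc(C=O)c1OS(=O)(=O)C(F)(F)F
F6 | step 10 | 2-(2-{[(tert-butyldimethylsilyl)oxy]methyl}-3-methoxy-4-[(1R)-1-methoxy-3-methylbutyl]phenoxy)-3-(methoxymethoxy)-5-methylbenzaldehyde | COc1c([C@@H](CC(C)C)OC)ccc(Oc2c(OCOC)cc(C)cc2C=O)c1CO[Si](C)(C)C(C)(C)C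
F7 | step 8 | methyl 3-[2-(1,3-dioxolan-2-yl)-6-(methoxymethoxy)-4-methylphenoxy]prop-2-ynoate | COC(=O)C#COc1c(OCOC)cc(C)cc1C1OCCO1
F8 | step 4 | 1,2-bis(methoxymethoxy)-4-methylbenzene | COCOc1ccc(C)cc1OCOC
F9 | step 4 | 2,3-bis(methoxymethoxy)-5-methylbenzaldehyde | COCOc1cc(C)cc(C=O)c1OCOC
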